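The vessel is closed, stirred and of constant volume, so what the readings do not show is still inside it, and at the last blue reading that is 75.0% of the charge.

common to all: substrate 0.050 M

| flask | coupling partner | temperature | remark | time |
|---|---|---|---|---|
| amber | 0.020 M | 35 °C | run made earlier |  |
| blue | 0.080 M | 60 °C | run made earlier |  |
| Tuesday's | 0.0400 M |  | at 40 °C throughout | 40 min |
| Wednesday's | 0.0400 M |  | at 80 °C until 3.0 min, from then on at 40 °C | 10 min |

- amber (time / min: target / %, substrate / %): 10.0: 0, 82; 20.0: 2, 71; 30.0: 0, 53; 40.0: 2, 44; 50.0: 4, 33; 60.0: 2, 27
- blue (time / min: target / %, substrate / %): 1.33: 0, 65; 2.50: 8, 43; 4.00: 8, 28; 5.00: 12, 20; 10.0: 20, 4; 15.0: 23, 2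

(readings scatter by 1.5 percentage points)

- which one finishes higher in amount of target, in percent of the substrate charged ("neither" within 2 percentage points) (Tuesday's / Wednesday's / neither)
- amount of target at the end, in percent of the substrate charged, Tuesday's
- amount of target at the end, in percent of the substrate charged, Wednesday's

- the numbers in the tables scatter with a standard deviation of 1.5 percentage points
- a reading or a percentage of target counts all its forms, free or not

Take the rungs from the fastest. In the blue run the substrate falls with a first-order half-life of about 2.15 min. Target arrives on a slower rung: at 5.00 min it reads 12%, about half of its last reading, with substrate already at 20%, so on this rung the flask holds something unseen between the two. The amber run has a half-life of about 31.8 min, which is far slower, and its target stays at a few points.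

These clocks differ, but dividing target gained by substrate lost removes time, and this gives the productive share, the part of the lost substrate that takes the road to target. The last blue reading gives 23.5%, and anything still on its way would raise it. Wednesday's partner charge, 0.800 of the substrate charge, exceeds that share, so I do not expect the partner to be the limiting reagent.

My reckoning is this. Wednesday's hot stage of 3.0 min outlasts blue's half-life at a higher temperature, so I expect about 23.5% of the charge as target. At amber's pace Tuesday's flask loses 56.0% in 40 min, which puts about 13.2% on the road, with target lagging behind it.

The forecast names Wednesday's, with 6% (3% to 10%) for Tuesday's and 14% (9% to 21%) for Wednesday's, holding that “the yield depends mainly on partner concentration”. I accept its Tuesday figure, but my Wednesday figure lies above its range.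

Tuesday's ends at 7.50% and Wednesday's at 27.4%, which lies above the forecast's range, and the flask that finishes higher is Wednesday's.

    substrate ⇌ dormant form (K = 9.00, k = 0.0290 s⁻¹, Ea = 92.0 kJ mol⁻¹, ΔH = −78.0 kJ mol⁻¹)
    substrate → intermediate (k = 0.0110 s⁻¹, Ea = 106 kJ mol⁻¹)
    coupling partner + intermediate → target (k = 0.350 M⁻¹ s⁻¹, Ea = 71.0 kJ mol⁻¹)
    crystals ⇌ target, rate k4*(cs4 - [target]) while solid is left; crystals form when [target] > cs4 (solubility = 39.0 mM, k = 0.160 s⁻¹)
    (constants at 80 °C)

In Wednesday's flask at 80 °C, the forward half-life of substrate toward the dormant form is 0.40 min, shorter than the 1.1 min toward the intermediate, a forward rate ratio of 2.6 at the start. At its end the dormant form holds 60.9%, and target plus intermediate per substrate lost comes to 36.6%, above the blue reading. A further flask, like Wednesday's but charged with 0.200 equiv of coupling partner, gives the same share, 36.6%, as 10.7% target and 24.5% intermediate.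

The runs are simulated on assumed constants, and the scatter is random.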